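**Retrosynthetic overview**

1. Numbering: ring A is the ten-membered carbocycle C1–C10 (C1 ketone, C4–C5 epoxide, C6 lactone oxygen, C8 methacrylate, C9 OH, C10 methyl); ring B is the butenolide (C6, C7, C11, C12, O; C13 = CH2OAc). The strategy rests on one feature of ring A: C2, the α-carbon of the C1 ketone, is bonded to C3, the allylic CH2 of the E-C4=C5 olefin that ends as the epoxide (a γ,δ-unsaturated ketone C1(=O)–C2–C3–C4=C5).
2. Key disconnection C2–C3: ring A comes from a twelve-membered allyl β-keto lactone (C2–C(=O)–O–C3) by palladium-induced loss of CO2. C7 goes through this step as a 3,4-dimethoxybenzyl (DMB) ether and not as the ketone, because the C2 enolate of the opened ion pair would otherwise close a six-membered aldol onto C7 (C2–C1–C10–C9–C8–C7).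
3. The lactone comes from acylketene macrolactonisation of a tert-butyl β-keto ester onto C3–OH. C9 and C10 come from a chelation-controlled acetate aldol and a Fráter–Seebach methylation, C6 from chelation-controlled addition of the C3–C5 alkenyl Grignard (from propargyl alcohol), and C7/C8 from diethyl L-tartrate.
4. After the contraction: C6 acrylate and C7 ketone, intramolecular Morita–Baylis–Hillman closure of ring B, 1,3-transposition of acetate to C13, PMB exchanged for methacrylate at C8, C9 desilylation, epoxidation of C4=C5 last.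
5. Ring order: twelve-membered lactone, then ring A, then ring B, then the epoxide.

Key step: step 18

Remark: 3,4-dimethoxybenzyl trichloroacetimidate is taken as a stock reagent (one operation from 3,4-dimethoxybenzyl alcohol and Cl3CCN); atom numbers are those of the overview throughout.

**Route**

Step 1
Reactants: 1 prop-2-yn-1-ol (propargyl alcohol)
Product: 2 (E)-3-iodo-2-methylprop-2-en-1-ol
Conditions: AlMe3 (3 equiv), Cp2ZrCl2 (0.25 equiv), CH2Cl2, 0 °C → rt; then I2, THF, −30 → 0 °C
Reagents that add atoms: trimethylaluminium C[Al](C)C; iodine II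
Why: Negishi zirconium-catalysed carboalumination adds methyl and aluminium syn across the alkyne with aluminium at the terminus, and iodinolysis with retention should give only the E-iodide (C3–C5 with the C4 methyl).

Step 2
Reactants: 2 (E)-3-iodo-2-methylprop-2-en-1-ol
Product: 3 triethyl{[(E)-3-iodo-2-methylprop-2-en-1-yl]oxy}silane
Conditions: Et3SiCl, imidazole, CH2Cl2, 0 °C
Reagents that add atoms: chlorotriethylsilane CC[Si](Cl)(CC)CC
Why: Standard silylation of the primary allylic alcohol; this primary TES ether is the silyl group that will be removed first (step 16).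

Step 3
Reactants: 4 diethyl L-tartrate
Product: 5 diethyl (2R,3R)-2-hydroxy-3-[(4-methoxybenzyl)oxy]butanedioate
Conditions: Ag2O (1.5 equiv), 4-methoxybenzyl bromide (1.1 equiv), CH2Cl2, rt, dark
Reagents that add atoms: 4-methoxybenzyl bromide COc1ccc(CBr)cc1
Why: Ag2O-mediated Williamson mono-alkylation under neutral conditions (no epimerisation); the two hydroxyls of the C2-symmetric diol are homotopic, so a single mono-ether should form, and it carries PMB on the future C8 oxygen.

Step 4
Reactants: 5 diethyl (2R,3R)-2-hydroxy-3-[(4-methoxybenzyl)oxy]butanedioate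
Product: 7 (3R,4S)-4-hydroxy-3-[(4-methoxybenzyl)oxy]oxolan-2-one, via dihydroxy ester 6 (not isolated)
Conditions: BH3·SMe2 (1.05 equiv), NaBH4 (5 mol %), THF, 0 °C → rt; H2O; then TsOH·H2O (cat.), CH2Cl2, rt
Reagents that add atoms: none
Why: Hydroxyl-directed borane reduction takes only the ester next to the free hydroxyl (hydride delivery from the alkoxyborane), and the new primary alcohol closes the γ-lactone onto the other ester, which tells the two chain ends apart (lactone carbonyl = C9, CH2O = C6).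

Step 5
Reactants: 7 (3R,4S)-4-hydroxy-3-[(4-methoxybenzyl)oxy]oxolan-2-one
Product: 8 (3R,4S)-4-[(3,4-dimethoxybenzyl)oxy]-3-[(4-methoxybenzyl)oxy]oxolan-2-one
Conditions: 3,4-dimethoxybenzyl trichloroacetimidate (1.5 equiv), CSA (cat.), CH2Cl2, 0 °C → rt
Reagents that add atoms: 3,4-dimethoxybenzyl 2,2,2-trichloroacetimidate COc1ccc(COC(=N)C(Cl)(Cl)Cl)cc1OC
Why: Acid-catalysed imidate O-alkylation avoids base (which would cause β-elimination in the lactone) and puts on the C7 oxygen the benzyl-type ether that DDQ cleaves before PMB.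

Step 6
Reactants: 8 (3R,4S)-4-[(3,4-dimethoxybenzyl)oxy]-3-[(4-methoxybenzyl)oxy]oxolan-2-one
Product: 9 (2R,3S)-3-[(3,4-dimethoxybenzyl)oxy]-4-hydroxy-N-methoxy-2-[(4-methoxybenzyl)oxy]-N-methylbutanamide
Conditions: Me(MeO)NH·HCl, AlMe3, CH2Cl2, 0 °C → rt
Reagents that add atoms: N,O-dimethylhydroxylamine hydrochloride CNOC.Cl
Why: Weinreb aminolysis of the lactone by the aluminium amide opens the ring, masks C9 as the N-methoxy-N-methylamide and frees the C6 primary alcohol.

Step 7
Reactants: 9 (2R,3S)-3-[(3,4-dimethoxybenzyl)oxy]-4-hydroxy-N-methoxy-2-[(4-methoxybenzyl)oxy]-N-methylbutanamide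
Product: 10 (2R,3R)-3-[(3,4-dimethoxybenzyl)oxy]-N-methoxy-2-[(4-methoxybenzyl)oxy]-N-methyl-4-oxobutanamide
Conditions: Dess–Martin periodinane, NaHCO3, CH2Cl2, 0 °C → rt; used crude
Reagents that add atoms: none
Why: Dess–Martin oxidation is non-basic, so the α-alkoxy aldehyde (C6) should form without epimerisation at C7.

Step 8
Reactants: 10 (2R,3R)-3-[(3,4-dimethoxybenzyl)oxy]-N-methoxy-2-[(4-methoxybenzyl)oxy]-N-methyl-4-oxobutanamide; 3 triethyl{[(E)-3-iodo-2-methylprop-2-en-1-yl]oxy}silane
Product: 12 (2R,3S,4R,5E)-3-[(3,4-dimethoxybenzyl)oxy]-4-hydroxy-N-methoxy-2-[(4-methoxybenzyl)oxy]-N,6-dimethyl-7-[(triethylsilyl)oxy]hept-5-enamide (C3–C9 unit; C6–OH syn to C7–ODMB), via alkenylmagnesium chloride 11 (not isolated)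
Conditions: 3, i-PrMgCl·LiCl, THF, 0 °C → rt; then added to 10 premixed with MgBr2·OEt2, CH2Cl2, −78 °C
Reagents that add atoms: none
Why: Cram-chelate Grignard addition, in which magnesium bridges the aldehyde oxygen and the α-ODMB oxygen so that the alkenyl group enters from the side of the C7 hydrogen and sets C6–OH syn to the C7 ether (the target C6 configuration); iodine–magnesium exchange keeps the E geometry and the Weinreb amide is inert at −78 °C.

Step 9
Reactants: 12 C3–C9 Weinreb amide with free C6–OH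
Product: 13 C6-O-triethylsilyl ether of 12 (C3 and C6 both TES)
Conditions: Et3SiCl, imidazole, DMAP (cat.), CH2Cl2, 0 °C → rt
Reagents that add atoms: chlorotriethylsilane CC[Si](Cl)(CC)CC
Why: Standard silylation; a secondary allylic TES ether at C6 is stable to the coming steps yet more labile than the later C9 TBS ether.

Step 10
Reactants: 13 bis-TES Weinreb amide
Product: 14 C9 aldehyde (α-OPMB at C8; C7–ODMB; C6–OTES; E-C4=C5; C3–OTES)
Conditions: i-Bu2AlH (1.5 equiv), THF, −78 °C; aq. potassium sodium tartrate; used crude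
Reagents that add atoms: none
Why: Reduction of the Weinreb amide stops at the chelated aluminium hemiaminal, which gives the aldehyde only on work-up.

Step 11
Reactants: 14 C9 aldehyde; 15 tert-butyl[(1-methoxyethenyl)oxy]dimethylsilane
Product: 16 methyl β-hydroxy ester (C1 ester; C10 = CH2; C9–OH syn to C8–OPMB)
Conditions: 15 (2 equiv), MgBr2·OEt2 (3 equiv), CH2Cl2, −78 → −30 °C; 1 N HCl
Reagents that add atoms: none
Why: Chelation-controlled Mukaiyama aldol, in which MgBr2 bridges the C9 aldehyde and the α-OPMB oxygen and the silyl ketene acetal adds anti to the C7 branch of the chelate, setting C9–OH syn to C8–OPMB.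

Step 12
Reactants: 16 methyl β-hydroxy ester
Product: 18 methyl ester with the C10 methyl anti to C9–OH, via dilithium alkoxide–enolate 17 (not isolated)
Conditions: LiN(i-Pr)2 (2.5 equiv), THF, −78 → −30 °C; MeI, DMPU, −78 → −20 °C; H2O
Reagents that add atoms: iodomethane CI
Why: Fráter–Seebach alkylation, in which the lithium-chelated alkoxide–enolate is methylated on the face away from the C8 side chain and so sets the C10 methyl anti to the C9 oxygen.

Step 13
Reactants: 18 anti-α-methyl-β-hydroxy methyl ester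
Product: 19 C9-O-tert-butyldimethylsilyl ether of 18
Conditions: TBSOTf, 2,6-lutidine, CH2Cl2, −78 → 0 °C
Reagents that add atoms: tert-butyldimethylsilyl triflate CC(C)(C)[Si](C)(C)OS(=O)(=O)C(F)(F)F
Why: Silyl triflate with a hindered base silylates the crowded secondary C9 alcohol without touching the ester or the TES ethers.

Step 14
Reactants: 19 C9–OTBS methyl ester
Product: 20 C1 aldehyde (C10 methyl; C9–OTBS)
Conditions: i-Bu2AlH (1.1 equiv), CH2Cl2, −78 °C; MeOH, aq. potassium sodium tartrate; used crude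
Reagents that add atoms: none
Why: Partial reduction of the methyl ester, the tetrahedral aluminium acetal being stable at −78 °C (helped by the β-silyloxy group), should stop at the aldehyde.

Step 15
Reactants: 20 C1 aldehyde; 21 tert-butyl diazoacetate
Product: 22 tert-butyl β-keto ester (C1 ketone; C2 = CH2; CO2t-Bu; C3 and C6 TES; C9 TBS)
Conditions: 21 (1.5 equiv), SnCl2 (10 mol %), CH2Cl2, rt
Reagents that add atoms: none
Why: Roskamp homologation (Lewis-acid-promoted addition of the diazo ester to the aldehyde, 1,2-hydride shift, loss of N2) gives the β-keto ester under neutral conditions that leave C10 configurationally intact.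

Step 16
Reactants: 22 bis-TES tert-butyl β-keto ester
Product: 23 hydroxy β-keto ester (C3–OH free; C6–OTES and C9–OTBS kept)
Conditions: PPTS (cat.), MeOH/CH2Cl2 1:4, −10 → 0 °C
Reagents that add atoms: none
Why: Acid-catalysed methanolysis removes the primary TES ether much faster than the secondary C6 TES and C9 TBS ethers.

Step 17
Reactants: 23 hydroxy β-keto ester
Product: 25 twelve-membered allyl β-keto lactone (skeleton descriptors 6R 7R 8R 9R 10S; E-C4=C5; C6–OTES; C7–ODMB; C8–OPMB; C9–OTBS), via acylketene 24 (not isolated)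
Conditions: toluene, reflux, 0.5 mM (syringe pump), 4 Å molecular sieves
Reagents that add atoms: none
Why: Thermolysis of the tert-butyl β-keto ester expels tert-butanol and gives the acylketene, which the C3 primary allylic alcohol traps at high dilution (acylketene macrolactonisation), and the neutral conditions leave C10 and the silyl ethers untouched.

Step 18
Reactants: 25 twelve-membered allyl β-keto lactone
Product: 26 (4E,6R,7R,8R,9R,10S)-9-[(tert-butyldimethylsilyl)oxy]-7-[(3,4-dimethoxybenzyl)oxy]-8-[(4-methoxybenzyl)oxy]-4,10-dimethyl-6-[(triethylsilyl)oxy]cyclodec-4-en-1-one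
Conditions: Pd(PPh3)4 (10 mol %), toluene (degassed, 2 mM), 40 °C
Reagents that add atoms: none
Why: Proposed new method: zerovalent palladium ionises the primary allylic C3–O bond of 25 to a π-allylpalladium β-keto carboxylate, loss of CO2 unmasks the enolate at C2 only, and C2 attacks C3 of the allyl unit, so that the O–C(=O) link is excised and the twelve-membered lactone becomes the ten-membered carbocycle. The closest known reactions are the Tsuji decarboxylative allylation of acyclic allyl β-keto esters and the Carroll rearrangement; new here is that the allyl ester is part of a macrocycle, so the allylation is a ring contraction. Ring A closes by C2–C3 bond formation within the palladium-bound ion pair, formally a ten-membered closure onto the CH2 terminus of the π-allyl unit with the enolate held near it through the metal. No stereocentre is created, and C10 is not epimerised because the enolate forms regiospecifically on the C2 side and no external base is present. The step needs attack at C3 and not C5 and retention of the E geometry: the unsubstituted terminus is favoured sterically, and the syn π-allyl (C6 syn to the C4 methyl) should be trapped in toluene faster than it isomerises. C7 is an ether and not a ketone so the C2 enolate cannot close a six-membered aldol, and high dilution suppresses dimerisation.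

Step 19
Reactants: 26 ten-membered ketone
Product: 27 C6 alcohol (C6–OH; C7–ODMB; C8–OPMB; C9–OTBS)
Conditions: HF·pyridine, pyridine, THF, 0 °C
Reagents that add atoms: none
Why: Buffered fluoride cleaves the secondary allylic TES ether selectively in the presence of the hindered C9 TBS ether.

Step 20
Reactants: 27 C6 alcohol
Product: 28 C6 acrylate
Conditions: acryloyl chloride, Et3N, DMAP (cat.), CH2Cl2, −40 → 0 °C
Reagents that add atoms: acryloyl chloride C=CC(=O)Cl
Why: Standard acylation of the only free hydroxyl; putting the acrylate on before C7 is oxidised avoids a free α-ketol at C6/C7.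

Step 21
Reactants: 28 C6 acrylate
Product: 29 C7 alcohol (C6 acrylate; C8–OPMB; C9–OTBS)
Conditions: DDQ (1.2 equiv), CH2Cl2/H2O (pH 7), 0 °C
Reagents that add atoms: none
Why: Oxidative cleavage of benzyl-type ethers by DDQ is fastest for the more electron-rich 3,4-dimethoxybenzyl group, so the C7 ether should go while the C8 PMB ether stays.

Step 22
Reactants: 29 C7 alcohol
Product: 30 C7 ketone (cyclodec-4-ene-1,7-dione with C6 acrylate; C8–OPMB; C9–OTBS)
Conditions: Dess–Martin periodinane, NaHCO3, CH2Cl2, 0 °C → rt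
Reagents that add atoms: none
Why: Dess–Martin oxidation under buffered non-basic conditions spares the C6 and C8 α-stereocentres, and in the closed ring the E-olefin forbids any transannular aldol of the 1,7-dione.

Step 23
Reactants: 30 keto acrylate
Product: 31 α-methylene-β-hydroxy-γ-lactone fused at C6–C7 (tertiary C7–OH; C7 configuration not defined; either epimer serves)
Conditions: PMe3 (0.5 equiv, 1 M in THF), t-BuOH/THF, rt
Reagents that add atoms: none
Why: Intramolecular Morita–Baylis–Hillman reaction, in which the phosphine adds to the acrylate, the phosphonium enolate closes ring B by 5-exo-trig aldol addition to the adjacent, doubly α-oxygenated and therefore activated C7 ketone, and proton transfer with loss of PMe3 gives the α-methylene lactone; the C7 carbinol centre is erased in step 24.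

Step 24
Reactants: 31 α-methylene-β-hydroxy lactone
Product: 33 butenolide with C13 acetate (C7=C11; CH2OAc on C11), via tertiary acetate 32 (not isolated)
Conditions: Ac2O, Et3N, DMAP (1.5 equiv), CH2Cl2, rt → 40 °C
Reagents that add atoms: acetic anhydride CC(=O)OC(C)=O
Why: Acetylation of the tertiary allylic alcohol followed by DMAP-mediated SN2′/SN2 (1,3) transposition of the acetate, driven by formation of the conjugated tetrasubstituted butenolide, moves the acetate to C13 and removes the C7 stereocentre.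

Step 25
Reactants: 33 butenolide acetate with C8–OPMB
Product: 34 C8 alcohol
Conditions: DDQ (1.5 equiv), CH2Cl2/H2O (pH 7), rt
Reagents that add atoms: none
Why: Oxidative PMB cleavage under neutral conditions, which avoids base-induced translactonisation to the C8 oxygen or acetate migration.

Step 26
Reactants: 34 C8 alcohol
Product: 35 C8 methacrylate (C9–OTBS)
Conditions: methacryloyl chloride, Et3N, DMAP (cat.), CH2Cl2, 0 °C
Reagents that add atoms: methacryloyl chloride CC(=C)C(=O)Cl
Why: Standard acylation of the only free hydroxyl at low temperature, done at once so that the C8 alcohol has no time to translactonise.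

Step 27
Reactants: 35 C8 methacrylate
Product: 36 C9 alcohol (4,5-deoxy target; E-C4=C5)
Conditions: HF·pyridine, THF, 0 °C → rt
Reagents that add atoms: none
Why: Acidic fluoride removes the TBS ether without acyl migration or retro-aldol of the β-hydroxy ketone, and it is done before epoxidation because the epoxide would not survive HF.

Step 28
Reactants: 36 C9 alcohol
Product: 37 target, (4R,5R,6S,8R,9R,10S)-13-acetoxy-4,5-epoxy-9-hydroxy-8-(methacryloyloxy)-1-oxogermacr-7(11)-en-12,6-olide
Conditions: mCPBA (1.1 equiv), NaHCO3, CH2Cl2, 0 °C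
Reagents that add atoms: 3-chloroperoxybenzoic acid OOC(=O)c1cccc(Cl)c1
Why: Prilezhaev epoxidation touches only the electron-rich trisubstituted C4=C5 olefin (butenolide and methacrylate are electron-poor) and is stereospecific, giving the trans-epoxide; the peracid should attack the outer face of the E-olefin of ring A (C6–H eclipsing the C4 methyl, C6–O on the attacked face), which sets C4 and C5 as (4R,5R).

**Compound list**

1 | prop-2-yn-1-ol (propargyl alcohol) | C#CCO | starting material
2 | (E)-3-iodo-2-methylprop-2-en-1-ol | OC/C(C)=C/I | intermediate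
3 | triethyl{[(E)-3-iodo-2-methylprop-2-en-1-yl]oxy}silane | CC[Si](CC)(CC)OC/C(C)=C/I | intermediate
4 | diethyl L-tartrate, diethyl (2R,3R)-2,3-dihydroxybutanedioate | CCOC(=O)[C@H](O)[C@@H](O)C(=O)OCC | starting material
5 | diethyl (2R,3R)-2-hydroxy-3-[(4-methoxybenzyl)oxy]butanedioate | CCOC(=O)[C@H](O)[C@@H](OCc1ccc(OC)cc1)C(=O)OCC | intermediate
6 | ethyl (2R,3S)-3,4-dihydroxy-2-[(4-methoxybenzyl)oxy]butanoate (not isolated) | OC[C@H](O)[C@@H](OCc1ccc(OC)cc1)C(=O)OCC | intermediate
7 | (3R,4S)-4-hydroxy-3-[(4-methoxybenzyl)oxy]oxolan-2-one | O=C1OC[C@H](O)[C@H]1OCc1ccc(OC)cc1 | intermediate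
8 | (3R,4S)-4-[(3,4-dimethoxybenzyl)oxy]-3-[(4-methoxybenzyl)oxy]oxolan-2-one | O=C1OC[C@H](OCc2ccc(OC)c(OC)c2)[C@H]1OCc1ccc(OC)cc1 | intermediate
9 | (2R,3S)-3-[(3,4-dimethoxybenzyl)oxy]-4-hydroxy-N-methoxy-2-[(4-methoxybenzyl)oxy]-N-methylbutanamide | OC[C@H](OCc1ccc(OC)c(OC)c1)[C@@H](OCc1ccc(OC)cc1)C(=O)N(C)OC | intermediate
10 | (2R,3R)-3-[(3,4-dimethoxybenzyl)oxy]-N-methoxy-2-[(4-methoxybenzyl)oxy]-N-methyl-4-oxobutanamide | O=C[C@H](OCc1ccc(OC)c(OC)c1)[C@@H](OCc1ccc(OC)cc1)C(=O)N(C)OC | intermediate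
11 | [(E)-2-methyl-3-(triethylsilyloxy)prop-1-en-1-yl]magnesium chloride, LiCl complex (not isolated) | CC[Si](CC)(CC)OC/C(C)=C/[Mg]Cl | intermediate
12 | (2R,3S,4R,5E)-3-[(3,4-dimethoxybenzyl)oxy]-4-hydroxy-N-methoxy-2-[(4-methoxybenzyl)oxy]-N,6-dimethyl-7-[(triethylsilyl)oxy]hept-5-enamide | CC[Si](CC)(CC)OC/C(C)=C/[C@@H](O)[C@H](OCc1ccc(OC)c(OC)c1)[C@@H](OCc1ccc(OC)cc1)C(=O)N(C)OC | intermediate
13 | C6-O-triethylsilyl ether of 12 (all-syn C6–OTES, C7–ODMB, C8–OPMB) | CC[Si](CC)(CC)OC/C(C)=C/[C@@H](O[Si](CC)(CC)CC)[C@H](OCc1ccc(OC)c(OC)c1)[C@@H](OCc1ccc(OC)cc1)C(=O)N(C)OC | intermediate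
14 | C9 aldehyde from 13 | CC[Si](CC)(CC)OC/C(C)=C/[C@@H](O[Si](CC)(CC)CC)[C@H](OCc1ccc(OC)c(OC)c1)[C@@H](OCc1ccc(OC)cc1)C=O | intermediate
15 | tert-butyl[(1-methoxyethenyl)oxy]dimethylsilane | C=C(OC)O[Si](C)(C)C(C)(C)C | starting material
16 | methyl β-hydroxy ester, C9–OH syn to C8–OPMB | CC[Si](CC)(CC)OC/C(C)=C/[C@@H](O[Si](CC)(CC)CC)[C@H](OCc1ccc(OC)c(OC)c1)[C@@H](OCc1ccc(OC)cc1)[C@H](O)CC(=O)OC | intermediate
17 | dilithium alkoxide–enolate of 16 (not isolated) | CC[Si](CC)(CC)OC/C(C)=C/[C@@H](O[Si](CC)(CC)CC)[C@H](OCc1ccc(OC)c(OC)c1)[C@@H](OCc1ccc(OC)cc1)[C@H]([O-])C=C([O-])OC.[Li+].[Li+] | intermediate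
18 | methyl ester with C10 methyl anti to C9–OH | CC[Si](CC)(CC)OC/C(C)=C/[C@@H](O[Si](CC)(CC)CC)[C@H](OCc1ccc(OC)c(OC)c1)[C@@H](OCc1ccc(OC)cc1)[C@H](O)[C@H](C)C(=O)OC | intermediate
19 | C9-O-tert-butyldimethylsilyl ether of 18 | CC[Si](CC)(CC)OC/C(C)=C/[C@@H](O[Si](CC)(CC)CC)[C@H](OCc1ccc(OC)c(OC)c1)[C@@H](OCc1ccc(OC)cc1)[C@H](O[Si](C)(C)C(C)(C)C)[C@H](C)C(=O)OC | intermediate
20 | C1 aldehyde from 19 | CC[Si](CC)(CC)OC/C(C)=C/[C@@H](O[Si](CC)(CC)CC)[C@H](OCc1ccc(OC)c(OC)c1)[C@@H](OCc1ccc(OC)cc1)[C@H](O[Si](C)(C)C(C)(C)C)[C@H](C)C=O | intermediate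
21 | tert-butyl diazoacetate | [N-]=[N+]=CC(=O)OC(C)(C)C | starting material
22 | tert-butyl β-keto ester (C1 ketone, C2 methylene, C3 and C6 TES, C9 TBS) | CC[Si](CC)(CC)OC/C(C)=C/[C@@H](O[Si](CC)(CC)CC)[C@H](OCc1ccc(OC)c(OC)c1)[C@@H](OCc1ccc(OC)cc1)[C@H](O[Si](C)(C)C(C)(C)C)[C@H](C)C(=O)CC(=O)OC(C)(C)C | intermediate
23 | hydroxy β-keto ester, C3–OH free | OC/C(C)=C/[C@@H](O[Si](CC)(CC)CC)[C@H](OCc1ccc(OC)c(OC)c1)[C@@H](OCc1ccc(OC)cc1)[C@H](O[Si](C)(C)C(C)(C)C)[C@H](C)C(=O)CC(=O)OC(C)(C)C | intermediate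
24 | acylketene from 23 (not isolated) | OC/C(C)=C/[C@@H](O[Si](CC)(CC)CC)[C@H](OCc1ccc(OC)c(OC)c1)[C@@H](OCc1ccc(OC)cc1)[C@H](O[Si](C)(C)C(C)(C)C)[C@H](C)C(=O)C=C=O | intermediate
25 | twelve-membered allyl β-keto lactone (6R,7R,8R,9R,10S; E-C4=C5) | O=C1CC(=O)OC/C(C)=C/[C@@H](O[Si](CC)(CC)CC)[C@H](OCc2ccc(OC)c(OC)c2)[C@@H](OCc2ccc(OC)cc2)[C@H](O[Si](C)(C)C(C)(C)C)[C@@H]1C | intermediate
26 | (4E,6R,7R,8R,9R,10S)-9-[(tert-butyldimethylsilyl)oxy]-7-[(3,4-dimethoxybenzyl)oxy]-8-[(4-methoxybenzyl)oxy]-4,10-dimethyl-6-[(triethylsilyl)oxy]cyclodec-4-en-1-one | O=C1CC/C(C)=C/[C@@H](O[Si](CC)(CC)CC)[C@H](OCc2ccc(OC)c(OC)c2)[C@@H](OCc2ccc(OC)cc2)[C@H](O[Si](C)(C)C(C)(C)C)[C@@H]1C | intermediate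
27 | C6 alcohol of ring A | O=C1CC/C(C)=C/[C@@H](O)[C@H](OCc2ccc(OC)c(OC)c2)[C@@H](OCc2ccc(OC)cc2)[C@H](O[Si](C)(C)C(C)(C)C)[C@@H]1C | intermediate
28 | C6 acrylate | O=C1CC/C(C)=C/[C@@H](OC(=O)C=C)[C@H](OCc2ccc(OC)c(OC)c2)[C@@H](OCc2ccc(OC)cc2)[C@H](O[Si](C)(C)C(C)(C)C)[C@@H]1C | intermediate
29 | C7 alcohol, C6 acrylate | O=C1CC/C(C)=C/[C@@H](OC(=O)C=C)[C@H](O)[C@@H](OCc2ccc(OC)cc2)[C@H](O[Si](C)(C)C(C)(C)C)[C@@H]1C | intermediate
30 | C7 ketone, C6 acrylate (cyclodec-4-ene-1,7-dione) | O=C1CC/C(C)=C/[C@@H](OC(=O)C=C)C(=O)[C@@H](OCc2ccc(OC)cc2)[C@H](O[Si](C)(C)C(C)(C)C)[C@@H]1C | intermediate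
31 | α-methylene-β-hydroxy-γ-lactone fused at C6–C7 (C7 not defined) | O=C1CC/C(C)=C/[C@H]2OC(=O)C(=C)C2(O)[C@@H](OCc3ccc(OC)cc3)[C@H](O[Si](C)(C)C(C)(C)C)[C@@H]1C | intermediate
32 | tertiary C7 acetate of 31 (not isolated) | O=C1CC/C(C)=C/[C@H]2OC(=O)C(=C)C2(OC(C)=O)[C@@H](OCc3ccc(OC)cc3)[C@H](O[Si](C)(C)C(C)(C)C)[C@@H]1C | intermediate
33 | butenolide with C13 acetate, C8–OPMB, C9–OTBS | O=C1CC/C(C)=C/[C@H]2OC(=O)C(COC(C)=O)=C2[C@@H](OCc3ccc(OC)cc3)[C@H](O[Si](C)(C)C(C)(C)C)[C@@H]1C | intermediate
34 | C8 alcohol | O=C1CC/C(C)=C/[C@H]2OC(=O)C(COC(C)=O)=C2[C@@H](O)[C@H](O[Si](C)(C)C(C)(C)C)[C@@H]1C | intermediate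
35 | C8 methacrylate, C9–OTBS | O=C1CC/C(C)=C/[C@H]2OC(=O)C(COC(C)=O)=C2[C@@H](OC(=O)C(C)=C)[C@H](O[Si](C)(C)C(C)(C)C)[C@@H]1C | intermediate
36 | C9 alcohol, 4,5-deoxy target | O=C1CC/C(C)=C/[C@H]2OC(=O)C(COC(C)=O)=C2[C@@H](OC(=O)C(C)=C)[C@H](O)[C@@H]1C | intermediate
37 | CNP0185951.1, (4R,5R,6S,8R,9R,10S)-13-acetoxy-4,5-epoxy-9-hydroxy-8-(methacryloyloxy)-1-oxogermacr-7(11)-en-12,6-olide | C=C(C)C(=O)O[C@@H]1C2=C(COC(C)=O)C(=O)O[C@@H]2[C@H]2O[C@]2(C)CCC(=O)[C@@H](C)[C@H]1O | target

**Step count and risks**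

Total step count: 28 (steps 1–2 make the alkenyl iodide 3; steps 3–28 are the main line).
Longest linear sequence: 26 steps (4 to 37, steps 3–28).

Steps most likely to fail:

1. Step 18 (proposed new method). After ionisation and loss of CO2 the palladium enolate may be protonated instead of allylated, giving the open-chain methyl ketone and a diene by β-hydride loss. It may also attack C5, lose the E geometry through syn–anti isomerisation of the π-allyl unit, or react between two molecules. Fallback by known chemistry, from 23 back to 26: ClCO2Me and pyridine should give the allylic methyl carbonate F1. Pd(PPh3)4 with 1,2-bis(diphenylphosphino)ethane in THF at high dilution should then close ring A by intramolecular Tsuji–Trost alkylation of the β-keto ester at C2 (the methoxide set free on ionisation is the base), giving the ten-membered 2-(tert-butoxycarbonyl) ketone F2. Heating F2 in wet toluene (acylketene, hydration, loss of CO2) should return 26.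

2. Step 23. Addition of the phosphonium enolate to the crowded C7 ketone may be slow, so that enolisation at C6 or C8 and oligomerisation of the acrylate take over. Fallback, from 30 back to 31: PhSLi (from PhSH and n-BuLi) in THF at −78 °C should add to the acrylate and the resulting lithium ester enolate should close ring B on C7 (tandem Michael–aldol), giving the α-(phenylthiomethyl)-β-hydroxy lactone F3. mCPBA (1 equiv, −78 °C) should give the sulfoxide F4. Warming F4 in toluene with CaCO3 (syn-elimination of the sulfenic acid; only the C11 hydrogen is available) should return 31.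

3. Step 8. Facial selectivity may be poor if a β-chelate through the C8 ether or the amide competes with the α-chelate, giving C6 epimers. Fallback, from the epimer mixture of 12 back to 12: Dess–Martin oxidation should give the enone F5. KBH(s-Bu)3 in THF at −78 °C should then reduce it by Felkin–Anh hydride delivery anti to the C7 ether, without chelation, setting C6–OH syn to C7–ODMB; 1,4-reduction is blocked by the disubstituted β-carbon.

Further compounds
F1 | step 18 | allylic methyl carbonate of 23 | COC(=O)OC/C(C)=C/[C@@H](O[Si](CC)(CC)CC)[C@H](OCc1ccc(OC)c(OC)c1)[C@@H](OCc1ccc(OC)cc1)[C@H](O[Si](C)(C)C(C)(C)C)[C@H](C)C(=O)CC(=O)OC(C)(C)C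
F2 | step 18 | ten-membered 2-(tert-butoxycarbonyl) ketone (26 with CO2t-Bu on C2; C2 not defined) | O=C1C(C(=O)OC(C)(C)C)C/C(C)=C/[C@@H](O[Si](CC)(CC)CC)[C@H](OCc2ccc(OC)c(OC)c2)[C@@H](OCc2ccc(OC)cc2)[C@H](O[Si](C)(C)C(C)(C)C)[C@@H]1C
F3 | step 23 | α-(phenylthiomethyl)-β-hydroxy-γ-lactone fused at C6–C7 (C7 and C11 not defined) | O=C1CC/C(C)=C/[C@H]2OC(=O)C(CSc3ccccc3)C2(O)[C@@H](OCc3ccc(OC)cc3)[C@H](O[Si](C)(C)C(C)(C)C)[C@@H]1C
F4 | step 23 | sulfoxide of F3 | O=C1CC/C(C)=C/[C@H]2OC(=O)C(CS(=O)c3ccccc3)C2(O)[C@@H](OCc3ccc(OC)cc3)[C@H](O[Si](C)(C)C(C)(C)C)[C@@H]1C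
F5 | step 8 | C6 enone from 12 | CC[Si](CC)(CC)OC/C(C)=C/C(=O)[C@H](OCc1ccc(OC)c(OC)c1)[C@@H](OCc1ccc(OC)cc1)C(=O)N(C)OC
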